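## Structural features

The target 19 is an achiral, linear tridepside: three highly substituted benzene rings joined head to tail by two aryl ester bonds and ending in a free carboxylic acid. There is no stereocentre, so nothing has to be set or preserved. Ring A is a 4-hydroxy-2,3-dimethoxy-6-methylbenzoyl group whose carbonyl carbon sits between a methoxy and a methyl group. Rings B and C are orsellinate units, each with a C2 hydroxyl hydrogen-bonded to its C1 carbonyl, a C6 methyl, and a C4 oxygen that carries the next acyl group. The fragile parts are the two depside bonds and the orsellinic acid terminus. The ring B–ring C ester is the weaker one, because its neighbouring C2 hydroxyl makes it a salicylate-type ester open to aminolysis and alcoholysis. The acid terminus can lose CO2 on heating. The real difficulty is the handling of oxygen functions: five phenolic oxygens of three kinds must be told apart, two hindered esters must be made, and the last operations must avoid bases and nucleophiles. Ring A adds its own regiochemical problem, a 1,2,3-trioxygenated ring with a carboxyl para to the one free oxygen. The key step exploits the substitution around each carboxyl-bearing C1. Rings B and C each have one ortho carbon blocked by methyl (C6) and one that can begin as C–H (C2), whereas ring A has both ortho positions filled (C2 methoxy, C6 methyl). A carbonyl-directed C–H oxygenation can therefore only install the two chelated hydroxyls.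

## Logic of the disconnections

**19 ⇒ 18.** The cut is the O–CH2 bond of the ester masking the ring C carboxyl. The last step must be neutral and free of nucleophiles, because both depside bonds and the acid terminus are already present. The ester must also outlast hot trifluoroacetic acid/anhydride and an oxidant in the key step. A plain benzyl ester is at risk of acidolysis there, so the 4-nitrobenzyl ester is used: it is inert to acid and still falls to hydrogen over Pd/C.

**18 ⇒ 15.** The cut is the two C2–O bonds of rings B and C. Removing both chelated hydroxyls turns rings B and C into 4-oxy-2-methylbenzoates that come from one purchasable acid. There is then no 2-hydroxyl to protect or to distinguish from the 4-hydroxyl anywhere in the assembly. The forward step must oxygenate two C–H bonds without harming ring A or three esters. A ring A acetate was weighed and set aside, because its removal would need a nucleophile after the salicylate-type ester bonds exist. Instead the ring A phenol is left free in 15. The anhydride of the medium converts it to a trifluoroacetate before the oxidant is added, the same masking that protects the newly formed phenols, and water removes it in the work-up.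

**15 ⇒ 14.** The cut is the O–Si bond on ring A. The ring A phenol must be masked while its acid is activated. A silyl ether cannot migrate as an acyl group could, and its removal by buffered fluoride happens while the esters are still plain aryl benzoates.

**14 ⇒ 12 + 6 (through 13).** The cut is the acyl C–O bond between the ring A carbonyl and the ring B oxygen. This is the convergent junction of the two branches. The forward step needs an acyl donor reactive enough to overcome two ortho substituents, hence the acid chloride 13.

**12 ⇒ 10 ⇒ 9 ⇒ 7.** The cuts are the ring A C1–carboxyl bond (carbonylation of 10), the S–O bond (10 to 9) and the Si–O bond (9 to 8, the reduced form of 7). Laid over ring A, 7 already has both methoxy groups, the methyl and the C4 oxygen in place. Its other oxygen, the one beside the methyl-bearing carbon, sits where the carboxyl carbon must go. So 7 serves only if that C–O bond is exchanged for a C–C bond. Carboxylating the free ring position of 8 instead would give an acid with one oxygen too many. The forward demands are discrimination between the two hydroxyls of 8 (one flanked by hydrogen, the other by methyl) and carbonylation at a doubly flanked carbon.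

**6 ⇒ 5 ⇒ 4 + 2.** The cuts are the O–Si bond on ring B and then the acyl C–O bond between the ring B carbonyl and the ring C oxygen. The ring B phenol must be masked by a group orthogonal to the hydrogenolysable ester of 2. A benzyl ether would not be orthogonal, so a silyl ether is used.

**4 and 2 ⇒ 1.** Both building blocks come from 1, by silylation of the phenol and by alkylation of the carboxylate. The only demand is chemoselectivity between the carboxyl and the phenol of 1.

## Other disconnections considered

**Alternative 1:** The cut runs through ring A itself, at C1–C6 and C3–C4, taking it back to two acyclic esters.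
- Forward step: under an alkoxide base, methyl 4-methoxyacetoacetate A2 would add through its C2 to methyl crotonate A3, and its methoxy-bearing carbon would then close onto the crotonate ester. This gives the cyclohexanedione A1 as a racemic mixture of epimers and enol forms. Its stereocentres vanish on dehydrogenation to methyl 2,4-dihydroxy-3-methoxy-6-methylbenzoate A4.
- In favour: the oxygen pattern and the methyl group of ring A are fixed by construction from cheap materials. The free C4 hydroxyl and the chelated C2 hydroxyl of A4 can be told apart reliably.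
- Against: it answers only ring A. A4 still needs aromatization of an alkoxy dione, 4-O protection, 2-O methylation and hydrolysis of a doubly ortho-substituted methyl ester before it can be coupled.
- Comparison on structure: A4 is the better entry to ring A. It does not depend on steric discrimination between the two hydroxyls of 8 or on carbonylation at a crowded carbon.
- Comparison on mechanism: the Michael–Dieckmann sequence is at least the equal of the palladium carbonylation in reliability.
- Comparison on step economy: it is clearly worse (at least five operations to a coupling-ready ring A acid against three from 7). It leaves the chelated hydroxyls of rings B and C unsolved, so it could only replace steps 5 to 7, not the key step.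

**Alternative 2:** The cut is at the C6–CH3 and C1–carboxyl bonds of an orsellinic unit.
- Forward step: 1-fluoro-3,5-dimethoxybenzene A5 would be lithiated between fluorine and methoxy and would lose fluoride to give 3,5-dimethoxybenzyne A6. A methyl organolithium would add at the aryne carbon remote from methoxy, and the aryl anion next to methoxy would be carboxylated to 2,4-dimethoxy-6-methylbenzoic acid A7.
- In favour: two bonds form in one flask with predictable aryne regiochemistry. Both ring oxygens are present before any ester bond exists, so no oxidation is ever run on a depside. On this concentration of risk it is the better plan. On mechanistic predictability it is the equal or the better of a twofold directed C–H oxygenation.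
- Against: A7 carries two methyl ethers that must be cleaved, while the two methyl ethers of ring A must stay. The cleavage must therefore be done on the monomer, followed by differentiation and protection of the 2- and 4-hydroxyls for two rings. That is the work the chosen plan avoids by never having a 2-hydroxyl to protect. A7 is also no simpler than purchasable 1.
- Comparison on step economy: worse, and it requires cryogenic organolithium chemistry.

**Alternative 3:** The cut takes ring B apart at C1–C2, C2–C3 and C4–C5 and builds it on a ring C ester.
- Forward step: irradiation of the diazoketone A8 would give, by Wolff rearrangement, the vinylketene A9. This would add (triisopropylsilyloxy)acetylene A10 in a [2+2] step. Four-electron ring opening, six-electron ring closure and tautomerization would then give the didepside A11, with the ring B 2-hydroxyl free and the 4-oxygen silylated.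
- In favour: the ring-forming step itself delivers the two ring B oxygens already differentiated, which is better than any protecting-group sequence. The conditions are neutral and tolerate the aryl ester. The benzyl groups of A11 leave in one hydrogenolysis, the equal of the chosen end game.
- Against: A8 needs diazo chemistry on an unsaturated half-ester, A10 is a sensitive ynol ether, and photochemical equipment is required. Ring C must be supplied already hydroxylated and benzylated, so only one of the two chelated hydroxyls is gained.
- Comparison: on structure it is convergent but builds a ring that can be bought. On mechanism it is well understood and regiochemically secure, the equal of the chosen step. On step economy it is worse.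

Key step: step 10

Remark on the chemistry: the target has no stereocentre, so the SMILES carry no stereodescriptors; reagent amounts and temperatures are proposals.

## Route

**Step 1**
Reactants: 1 4-hydroxy-2-methylbenzoic acid
Product: 2 4-nitrobenzyl 4-hydroxy-2-methylbenzoate
Conditions: 4-nitrobenzyl bromide, KHCO3, DMF, rt to 40 °C
Reagents that add atoms: 4-nitrobenzyl bromide, O=[N+]([O-])c1ccc(CBr)cc1
Why: Carboxylate O-alkylation (SN2); bicarbonate ionizes the acid but not the phenol, so only the ester forms.

**Step 2**
Reactants: 1 4-hydroxy-2-methylbenzoic acid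
Product: 4 4-(tert-butyldimethylsilyloxy)-2-methylbenzoic acid, via bis-silyl derivative 3 (not isolated)
Conditions: TBSCl (2.4 equiv), imidazole, DMF, rt; then AcOH, THF/H2O, rt
Reagents that add atoms: tert-butyldimethylsilyl chloride, CC(C)(C)[Si](C)(C)Cl
Why: Silylation of both acidic groups followed by selective solvolysis of the silyl ester, which is far more labile than the aryl silyl ether.

**Step 3**
Reactants: 4 4-(tert-butyldimethylsilyloxy)-2-methylbenzoic acid; 2 4-nitrobenzyl 4-hydroxy-2-methylbenzoate
Product: 5 4-nitrobenzyl 4-{[4-(tert-butyldimethylsilyloxy)-2-methylbenzoyl]oxy}-2-methylbenzoate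
Conditions: EDC·HCl, DMAP (0.2 equiv), CH2Cl2, 0 °C to rt
Reagents that add atoms: none
Why: Steglich esterification; the acid has a single ortho substituent, so carbodiimide activation with DMAP acyl transfer should suffice.

**Step 4**
Reactants: 5 4-nitrobenzyl 4-{[4-(tert-butyldimethylsilyloxy)-2-methylbenzoyl]oxy}-2-methylbenzoate
Product: 6 4-nitrobenzyl 4-[(4-hydroxy-2-methylbenzoyl)oxy]-2-methylbenzoate
Conditions: HF·pyridine, THF/pyridine, 0 °C to rt
Reagents that add atoms: none
Why: Fluoride cleavage of an aryl silyl ether under buffered, non-basic conditions; basic fluoride sources are avoided because nitrobenzyl and aryl esters are base-sensitive.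

**Step 5**
Reactants: 7 coenzyme Q0 (2,3-dimethoxy-5-methyl-1,4-benzoquinone)
Product: 9 2,3-dimethoxy-6-methyl-4-(triisopropylsilyloxy)phenol, via hydroquinone 8 (not isolated)
Conditions: H2 (1 atm), Pd/C, THF, rt; filter under Ar; then TIPSCl (1.05 equiv), imidazole, DMF, 0 °C
Reagents that add atoms: triisopropylsilyl chloride, CC(C)[Si](Cl)(C(C)C)C(C)C
Why: Catalytic hydrogenation of the quinone, then regioselective silylation: the hydroxyl between methoxy and hydrogen is more accessible and more acidic than the one between methoxy and methyl, and the bulky silyl chloride should take only the former.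

**Step 6**
Reactants: 9 2,3-dimethoxy-6-methyl-4-(triisopropylsilyloxy)phenol
Product: 10 2,3-dimethoxy-6-methyl-4-(triisopropylsilyloxy)phenyl trifluoromethanesulfonate
Conditions: Tf2O, pyridine, CH2Cl2, 0 °C
Reagents that add atoms: trifluoromethanesulfonic anhydride, O=S(=O)(OS(=O)(=O)C(F)(F)F)C(F)(F)F
Why: O-sulfonylation of the remaining phenol; the small, highly electrophilic anhydride reaches even a doubly flanked hydroxyl.

**Step 7**
Reactants: 10 2,3-dimethoxy-6-methyl-4-(triisopropylsilyloxy)phenyl trifluoromethanesulfonate
Product: 12 2,3-dimethoxy-6-methyl-4-(triisopropylsilyloxy)benzoic acid, via acetic mixed anhydride 11 (not isolated)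
Conditions: CO (1 atm), Pd(OAc)2 (5 mol%), dppf (10 mol%), KOAc, DMSO, 80 °C; aq. citric acid work-up
Reagents that add atoms: carbon monoxide, [C-]#[O+]; potassium acetate, CC(=O)[O-].[K+]
Why: Palladium-catalysed hydroxycarbonylation of an aryl triflate: zerovalent palladium inserts into the C–O bond, CO inserts, acetate captures the acyl complex of divalent palladium as the mixed anhydride, and water cleaves this at the unhindered acetyl carbonyl; this is the step that swaps the quinone oxygen for the carboxyl carbon.

**Step 8**
Reactants: 12 2,3-dimethoxy-6-methyl-4-(triisopropylsilyloxy)benzoic acid; 6 4-nitrobenzyl 4-[(4-hydroxy-2-methylbenzoyl)oxy]-2-methylbenzoate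
Product: 14 4-nitrobenzyl 4-{[4-({2,3-dimethoxy-6-methyl-4-(triisopropylsilyloxy)benzoyl}oxy)-2-methylbenzoyl]oxy}-2-methylbenzoate, via acid chloride 13 (not isolated)
Conditions: (COCl)2, cat. DMF, CH2Cl2, 0 °C to rt; evaporate; then 6, Et3N, DMAP (cat.), CH2Cl2, 0 °C to rt
Reagents that add atoms: none
Why: Acid chloride formation (chloroiminium activation) and nucleophilic acyl substitution by the phenol; the silyl ether cannot transfer to the phenol as an acyl protecting group could.

**Step 9**
Reactants: 14 4-nitrobenzyl 4-{[4-({2,3-dimethoxy-6-methyl-4-(triisopropylsilyloxy)benzoyl}oxy)-2-methylbenzoyl]oxy}-2-methylbenzoate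
Product: 15 4-nitrobenzyl 4-({4-[(4-hydroxy-2,3-dimethoxy-6-methylbenzoyl)oxy]-2-methylbenzoyl}oxy)-2-methylbenzoate
Conditions: HF·pyridine, THF/pyridine, 0 °C to rt
Reagents that add atoms: none
Why: Buffered fluoride desilylation; at this stage all three esters are plain benzoates without an ortho hydroxyl and should be untouched.

**Step 10**
Reactants: 15 4-nitrobenzyl 4-({4-[(4-hydroxy-2,3-dimethoxy-6-methylbenzoyl)oxy]-2-methylbenzoyl}oxy)-2-methylbenzoate
Product: 18 4-nitrobenzyl 2-hydroxy-4-({2-hydroxy-4-[(4-hydroxy-2,3-dimethoxy-6-methylbenzoyl)oxy]-6-methylbenzoyl}oxy)-6-methylbenzoate, via ring A trifluoroacetate 16 (not isolated), via tris(trifluoroacetate) 17 (not isolated)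
Conditions: TFA/TFAA (3:1), rt, 30 min; then [RuCl2(p-cymene)]2 (10 mol%), PhI(OCOCF3)2 (3 equiv), 80 °C; concentrate; THF/H2O, rt
Reagents that add atoms: [bis(trifluoroacetoxy)iodo]benzene, O=C(OI(OC(=O)C(F)(F)F)c1ccccc1)C(F)(F)F
Why: The anhydride first acylates the ring A phenol, so the oxidant meets only an electron-poor aryl trifluoroacetate. In the acid, [RuCl2(p-cymene)]2 becomes a trifluoroacetate complex of divalent ruthenium, which binds an ester carbonyl and cleaves the C2–H bond of that benzoyl ring by carboxylate-assisted metalation to a five-membered ruthenacycle. The trivalent iodine reagent oxidizes this to an aryl complex of tetravalent ruthenium, and C–O reductive elimination gives the aryl trifluoroacetate and returns divalent ruthenium; the same events follow on the other ring. The closest known reaction is the ruthenium-catalysed, ester-directed ortho-hydroxylation of alkyl benzoates with this oxidant and medium; aryl esters as directing groups and the twofold course stretch its scope, not its type. No ring is closed and no stereocentre is formed. Site selectivity is required and the substrate supplies it: C6 of rings B and C is methylated, so C2 is the only ortho C–H each carbonyl can reach through a five-membered chelate, and ring A has methoxy and methyl at both ortho positions. Each new phenol is held as its trifluoroacetate, which blocks further oxidation, and all three trifluoroacetates are hydrolysed by water in the work-up.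

**Step 11**
Reactants: 18 4-nitrobenzyl 2-hydroxy-4-({2-hydroxy-4-[(4-hydroxy-2,3-dimethoxy-6-methylbenzoyl)oxy]-6-methylbenzoyl}oxy)-6-methylbenzoate
Product: 19 2-hydroxy-4-({2-hydroxy-4-[(4-hydroxy-2,3-dimethoxy-6-methylbenzoyl)oxy]-6-methylbenzoyl}oxy)-6-methylbenzoic acid (CNP0319613.0)
Conditions: H2 (1 atm), Pd/C, THF/EtOAc, rt; dilute HCl wash
Reagents that add atoms: none
Why: Hydrogenation of the nitro group and hydrogenolysis of the resulting 4-aminobenzyl ester; the conditions are neutral and free of nucleophiles, so the depside bonds and the acid terminus are not endangered.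

## Compound list

1 | 4-hydroxy-2-methylbenzoic acid | Cc1cc(O)ccc1C(=O)O | starting material
2 | 4-nitrobenzyl 4-hydroxy-2-methylbenzoate | Cc1cc(O)ccc1C(=O)OCc1ccc(cc1)[N+](=O)[O-] | intermediate
3 | tert-butyldimethylsilyl 4-(tert-butyldimethylsilyloxy)-2-methylbenzoate (not isolated) | Cc1cc(O[Si](C)(C)C(C)(C)C)ccc1C(=O)O[Si](C)(C)C(C)(C)C | intermediate
4 | 4-(tert-butyldimethylsilyloxy)-2-methylbenzoic acid | Cc1cc(O[Si](C)(C)C(C)(C)C)ccc1C(=O)O | intermediate
5 | 4-nitrobenzyl 4-{[4-(tert-butyldimethylsilyloxy)-2-methylbenzoyl]oxy}-2-methylbenzoate | Cc1cc(O[Si](C)(C)C(C)(C)C)ccc1C(=O)Oc1ccc(C(=O)OCc2ccc(cc2)[N+](=O)[O-])c(C)c1 | intermediate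
6 | 4-nitrobenzyl 4-[(4-hydroxy-2-methylbenzoyl)oxy]-2-methylbenzoate | Cc1cc(O)ccc1C(=O)Oc1ccc(C(=O)OCc2ccc(cc2)[N+](=O)[O-])c(C)c1 | intermediate
7 | coenzyme Q0 (2,3-dimethoxy-5-methyl-1,4-benzoquinone) | COC1=C(OC)C(=O)C(C)=CC1=O | starting material
8 | 2,3-dimethoxy-5-methylbenzene-1,4-diol (not isolated) | COc1c(O)cc(C)c(O)c1OC | intermediate
9 | 2,3-dimethoxy-6-methyl-4-(triisopropylsilyloxy)phenol | COc1c(O[Si](C(C)C)(C(C)C)C(C)C)cc(C)c(O)c1OC | intermediate
10 | 2,3-dimethoxy-6-methyl-4-(triisopropylsilyloxy)phenyl trifluoromethanesulfonate | COc1c(O[Si](C(C)C)(C(C)C)C(C)C)cc(C)c(OS(=O)(=O)C(F)(F)F)c1OC | intermediate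
11 | acetic 2,3-dimethoxy-6-methyl-4-(triisopropylsilyloxy)benzoic anhydride (not isolated) | COc1c(O[Si](C(C)C)(C(C)C)C(C)C)cc(C)c(C(=O)OC(C)=O)c1OC | intermediate
12 | 2,3-dimethoxy-6-methyl-4-(triisopropylsilyloxy)benzoic acid | COc1c(O[Si](C(C)C)(C(C)C)C(C)C)cc(C)c(C(=O)O)c1OC | intermediate
13 | 2,3-dimethoxy-6-methyl-4-(triisopropylsilyloxy)benzoyl chloride (not isolated) | COc1c(O[Si](C(C)C)(C(C)C)C(C)C)cc(C)c(C(Cl)=O)c1OC | intermediate
14 | 4-nitrobenzyl 4-{[4-({2,3-dimethoxy-6-methyl-4-(triisopropylsilyloxy)benzoyl}oxy)-2-methylbenzoyl]oxy}-2-methylbenzoate | COc1c(O[Si](C(C)C)(C(C)C)C(C)C)cc(C)c(C(=O)Oc2ccc(C(=O)Oc3ccc(C(=O)OCc4ccc(cc4)[N+](=O)[O-])c(C)c3)c(C)c2)c1OC | intermediate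
15 | 4-nitrobenzyl 4-({4-[(4-hydroxy-2,3-dimethoxy-6-methylbenzoyl)oxy]-2-methylbenzoyl}oxy)-2-methylbenzoate (key-step precursor) | COc1c(O)cc(C)c(C(=O)Oc2ccc(C(=O)Oc3ccc(C(=O)OCc4ccc(cc4)[N+](=O)[O-])c(C)c3)c(C)c2)c1OC | intermediate
16 | ring A 4-O-trifluoroacetyl derivative of 15 (not isolated) | COc1c(OC(=O)C(F)(F)F)cc(C)c(C(=O)Oc2ccc(C(=O)Oc3ccc(C(=O)OCc4ccc(cc4)[N+](=O)[O-])c(C)c3)c(C)c2)c1OC | intermediate
17 | tris(trifluoroacetate) of 18 (not isolated) | COc1c(OC(=O)C(F)(F)F)cc(C)c(C(=O)Oc2cc(C)c(C(=O)Oc3cc(C)c(C(=O)OCc4ccc(cc4)[N+](=O)[O-])c(OC(=O)C(F)(F)F)c3)c(OC(=O)C(F)(F)F)c2)c1OC | intermediate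
18 | 4-nitrobenzyl 2-hydroxy-4-({2-hydroxy-4-[(4-hydroxy-2,3-dimethoxy-6-methylbenzoyl)oxy]-6-methylbenzoyl}oxy)-6-methylbenzoate (key-step product) | COc1c(O)cc(C)c(C(=O)Oc2cc(C)c(C(=O)Oc3cc(C)c(C(=O)OCc4ccc(cc4)[N+](=O)[O-])c(O)c3)c(O)c2)c1OC | intermediate
19 | 2-hydroxy-4-({2-hydroxy-4-[(4-hydroxy-2,3-dimethoxy-6-methylbenzoyl)oxy]-6-methylbenzoyl}oxy)-6-methylbenzoic acid | COc1c(O)cc(C)c(C(=O)Oc2cc(C)c(C(=O)Oc3cc(C)c(C(=O)O)c(O)c3)c(O)c2)c1OC | target

## Step count and risks

Total step count: 11. Longest linear sequence: 7 steps (7 to 19 through steps 5 to 11; the branch from 1 through steps 1 or 2, 3, 4 and 8 to 11 is equally long).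

**Step 10 (key step).** The most likely failure is incomplete oxygenation of ring B. Its directing carbonyl is an aryl ester, a weaker donor than an alkyl ester, and metalation must happen twice on one molecule. Two further processes could compete in the hot acid:
- acyl exchange at the ring A–ring B ester, whose electron-rich, doubly ortho-substituted acyl group ionizes easily;
- oxygenation ortho to an ester oxygen through a six-membered chelate.

The fallback installs the hydroxyl on the monomer, where the directing group is an alkyl ester, and then builds the depside with the chelated hydroxyls left free. It sets out from 2 and returns at 18. In the same medium, 2 is trifluoroacetylated to 4-nitrobenzyl 2-methyl-4-(trifluoroacetoxy)benzoate F1 (in the flask), oxygenated at its single free ortho position to 4-nitrobenzyl 2-methyl-4,6-bis(trifluoroacetoxy)benzoate F2 (in the flask), and hydrolysed to 4-nitrobenzyl 2,4-dihydroxy-6-methylbenzoate F3. Acid chloride 13 acylates the non-chelated C4 hydroxyl of F3 (pyridine, CH2Cl2) to give 4-nitrobenzyl 4-{[2,3-dimethoxy-6-methyl-4-(triisopropylsilyloxy)benzoyl]oxy}-2-hydroxy-6-methylbenzoate F4. Hydrogenation over Pd/C frees 4-{[2,3-dimethoxy-6-methyl-4-(triisopropylsilyloxy)benzoyl]oxy}-2-hydroxy-6-methylbenzoic acid F5. Carbodiimide coupling (DCC, cat. DMAP) of F5 with a second portion of F3, again at its C4 hydroxyl, gives the ring A silyl ether of 18, F6. HF·pyridine then delivers 18.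

**Step 5.** The likely failure is loss of regiocontrol or double silylation, together with air reoxidation of the hydroquinone before it is capped. The two hydroxyls differ only by a neighbouring hydrogen versus methyl. The fallback differentiates them by selective removal instead of selective introduction. It sets out from 8 and returns at 10. Both hydroxyls are triflated (Tf2O, pyridine) to 2,3-dimethoxy-5-methyl-1,4-phenylene bis(trifluoromethanesulfonate) F7. The triflate flanked by hydrogen is cleaved at sulfur with Et4NOH in dioxane, since it is the more open site and has the better phenoxide leaving group, giving 4-hydroxy-2,3-dimethoxy-6-methylphenyl trifluoromethanesulfonate F8. Silylation with TIPSCl and imidazole gives 10.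

**Step 7.** The likely failure is slow insertion of zerovalent palladium into the C–O bond of an electron-rich, doubly flanked triflate under CO. Sulfonate hydrolysis or silyl ether loss in warm acetate/DMSO could then take over. The fallback introduces the carbon by cross-coupling and oxidizes it afterwards. It sets out from 10 and returns at 12. Suzuki–Miyaura coupling with potassium vinyltrifluoroborate (Pd(OAc)2, SPhos, Cs2CO3, THF/H2O) gives (4-ethenyl-2,3-dimethoxy-5-methylphenoxy)triisopropylsilane F9. Lemieux–Johnson cleavage (OsO4 cat., NaIO4, 2,6-lutidine, dioxane/H2O) gives 2,3-dimethoxy-6-methyl-4-(triisopropylsilyloxy)benzaldehyde F10. Pinnick oxidation (NaClO2, NaH2PO4, 2-methyl-2-butene) gives 12.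

**Step 8.** The likely failure is sluggish acylation at a carbonyl shielded by methoxy and methyl. That would leave time for phenoxide-mediated ester exchange within 6. The fallback replaces attack on a shielded acid chloride by acyl transfer from an ionizing mixed anhydride, which works best with such electron-rich, doubly ortho-substituted acids. It sets out from 12 and 6 and returns at 14. With TFAA in toluene at rt, 12 forms 2,3-dimethoxy-6-methyl-4-(triisopropylsilyloxy)benzoic trifluoroacetic anhydride F11 in the flask, which acylates 6 to give 14.

## Further compounds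

F1 | step 10 | 4-nitrobenzyl 2-methyl-4-(trifluoroacetoxy)benzoate | Cc1cc(OC(=O)C(F)(F)F)ccc1C(=O)OCc1ccc(cc1)[N+](=O)[O-]
F2 | step 10 | 4-nitrobenzyl 2-methyl-4,6-bis(trifluoroacetoxy)benzoate | Cc1cc(OC(=O)C(F)(F)F)cc(OC(=O)C(F)(F)F)c1C(=O)OCc1ccc(cc1)[N+](=O)[O-]
F3 | step 10 | 4-nitrobenzyl 2,4-dihydroxy-6-methylbenzoate | Cc1cc(O)cc(O)c1C(=O)OCc1ccc(cc1)[N+](=O)[O-]
F4 | step 10 | 4-nitrobenzyl 4-{[2,3-dimethoxy-6-methyl-4-(triisopropylsilyloxy)benzoyl]oxy}-2-hydroxy-6-methylbenzoate | COc1c(O[Si](C(C)C)(C(C)C)C(C)C)cc(C)c(C(=O)Oc2cc(C)c(C(=O)OCc3ccc(cc3)[N+](=O)[O-])c(O)c2)c1OC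
F5 | step 10 | 4-{[2,3-dimethoxy-6-methyl-4-(triisopropylsilyloxy)benzoyl]oxy}-2-hydroxy-6-methylbenzoic acid | COc1c(O[Si](C(C)C)(C(C)C)C(C)C)cc(C)c(C(=O)Oc2cc(C)c(C(=O)O)c(O)c2)c1OC
F6 | step 10 | 4-nitrobenzyl 4-{[4-({2,3-dimethoxy-6-methyl-4-(triisopropylsilyloxy)benzoyl}oxy)-2-hydroxy-6-methylbenzoyl]oxy}-2-hydroxy-6-methylbenzoate | COc1c(O[Si](C(C)C)(C(C)C)C(C)C)cc(C)c(C(=O)Oc2cc(C)c(C(=O)Oc3cc(C)c(C(=O)OCc4ccc(cc4)[N+](=O)[O-])c(O)c3)c(O)c2)c1OC
F7 | step 5 | 2,3-dimethoxy-5-methyl-1,4-phenylene bis(trifluoromethanesulfonate) | COc1c(OS(=O)(=O)C(F)(F)F)cc(C)c(OS(=O)(=O)C(F)(F)F)c1OC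
F8 | step 5 | 4-hydroxy-2,3-dimethoxy-6-methylphenyl trifluoromethanesulfonate | COc1c(O)cc(C)c(OS(=O)(=O)C(F)(F)F)c1OC
F9 | step 7 | (4-ethenyl-2,3-dimethoxy-5-methylphenoxy)triisopropylsilane | COc1c(O[Si](C(C)C)(C(C)C)C(C)C)cc(C)c(C=C)c1OC
F10 | step 7 | 2,3-dimethoxy-6-methyl-4-(triisopropylsilyloxy)benzaldehyde | COc1c(O[Si](C(C)C)(C(C)C)C(C)C)cc(C)c(C=O)c1OC
F11 | step 8 | 2,3-dimethoxy-6-methyl-4-(triisopropylsilyloxy)benzoic trifluoroacetic anhydride | COc1c(O[Si](C(C)C)(C(C)C)C(C)C)cc(C)c(C(=O)OC(=O)C(F)(F)F)c1OC
A1 | alternative 1 | methyl 3-methoxy-6-methyl-2,4-dioxocyclohexane-1-carboxylate (racemic, mixture of epimers and enol forms) | COC(=O)C1C(C)CC(=O)C(OC)C1=O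
A2 | alternative 1 | methyl 4-methoxy-3-oxobutanoate (methyl 4-methoxyacetoacetate) | COCC(=O)CC(=O)OC
A3 | alternative 1 | methyl (E)-but-2-enoate (methyl crotonate) | C/C=C/C(=O)OC
A4 | alternative 1 | methyl 2,4-dihydroxy-3-methoxy-6-methylbenzoate | COC(=O)c1c(C)cc(O)c(OC)c1O
A5 | alternative 2 | 1-fluoro-3,5-dimethoxybenzene | COc1cc(F)cc(OC)c1
A6 | alternative 2 | 3,5-dimethoxybenzyne | COC1=CC(OC)=CC#C1
A7 | alternative 2 | 2,4-dimethoxy-6-methylbenzoic acid | COc1cc(C)c(C(=O)O)c(OC)c1
A8 | alternative 3 | benzyl 2-(benzyloxy)-4-{[(2E)-5-diazo-3-methyl-4-oxopent-2-enoyl]oxy}-6-methylbenzoate | [N-]=[N+]=CC(=O)/C(C)=C/C(=O)Oc1cc(C)c(C(=O)OCc2ccccc2)c(OCc2ccccc2)c1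
A9 | alternative 3 | benzyl 2-(benzyloxy)-6-methyl-4-{[(2E)-3-methyl-5-oxopenta-2,4-dienoyl]oxy}benzoate (vinylketene) | O=C=C/C(C)=C/C(=O)Oc1cc(C)c(C(=O)OCc2ccccc2)c(OCc2ccccc2)c1
A10 | alternative 3 | (ethynyloxy)triisopropylsilane ((triisopropylsilyloxy)acetylene) | C#CO[Si](C(C)C)(C(C)C)C(C)C
A11 | alternative 3 | benzyl 2-(benzyloxy)-4-{[2-hydroxy-6-methyl-4-(triisopropylsilyloxy)benzoyl]oxy}-6-methylbenzoate | Cc1cc(O[Si](C(C)C)(C(C)C)C(C)C)cc(O)c1C(=O)Oc1cc(C)c(C(=O)OCc2ccccc2)c(OCc2ccccc2)c1
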